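**Plan**

1. Retrosynthesis: the three aryl O–S bonds are cut first (back to kaempferol), then the three ether O–C bonds, then ring A at C4a–C5, C5–C6 and C7–C8 (C8–C8a traces back to a 1,2-shift), and last the C2–C1' bond to ring B, leaving comenic acid as ring C.
2. Enabling feature: ring A is a benzene ring with meta oxygens at C5 and C7, sharing the C4a–C8a bond with the pyranone ring C. O5 is a free hydroxyl peri to the C4 carbonyl and O7 must be different from it, which is the pattern a ketene/1-alkoxyalkyne benzannulation on a pyranonyl diazo ketone produces.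
3. Forward order: ring C is bought (comenic acid), brominated at C6 and protected; ring B is joined by Suzuki coupling; the carboxyl group becomes a diazoacetyl group (its carbon ends as C5, the diazomethane carbon as C8); ring A is then closed with ethoxyacetylene.
4. Endgame: BBr3 frees all hydroxyls, and SO3·NMe3 sulfates O3, O7 and O4' while the chelated 5-OH stays free.
5. Stereochemistry: the target has no stereocentre and no stereogenic double bond; only regiochemistry has to be secured, by the polarisation of the ynol ether and by the single carbon neighbour of the ketene-bearing ring carbon.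

Key step: step 7

Assumption: the target is drawn as the free tris(hydrogen sulfate); such esters are normally handled as salts, so step 9 ends with cation exchange to the acid form and the neutral formula is given (storage as the trisodium salt is advisable).

**Step 1**
Reactants: 1 comenic acid (5-hydroxy-4-oxo-4H-pyran-2-carboxylic acid)
Product: 2 6-bromo-5-hydroxy-4-oxo-4H-pyran-2-carboxylic acid
Conditions: Br2 (1.05 equiv), H2O, 20 °C
Reagents that add atoms: bromine, BrBr
Why: Electrophilic bromination of the enolic 5-hydroxy-4-pyranone goes to the only free carbon ortho to the hydroxyl (C6), as in the halogenation of kojic acid.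

**Step 2**
Reactants: 2 6-bromo-5-hydroxy-4-oxo-4H-pyran-2-carboxylic acid
Product: 3 benzyl 5-(benzyloxy)-6-bromo-4-oxo-4H-pyran-2-carboxylate
Conditions: BnBr (2.4 equiv), K2CO3, DMF, 50 °C
Reagents that add atoms: benzyl bromide, BrCc1ccccc1
Why: Double SN2 alkylation (Williamson ether synthesis at the enolic oxygen and carboxylate alkylation) protects both acidic groups in one operation.

**Step 3**
Reactants: 3 benzyl 5-(benzyloxy)-6-bromo-4-oxo-4H-pyran-2-carboxylate; 4 4-(benzyloxy)phenylboronic acid
Product: 5 benzyl 5-(benzyloxy)-6-[4-(benzyloxy)phenyl]-4-oxo-4H-pyran-2-carboxylate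
Conditions: Pd(PPh3)4 (5 mol %), K3PO4, 1,4-dioxane/H2O (10:1), 85 °C
Reagents that add atoms: none
Why: Suzuki–Miyaura coupling; the C6–Br bond belongs to a β-bromo enone (a vinylogous acyl bromide) and adds readily to zerovalent palladium, and the mild phosphate base in a medium with little water spares the benzyl ester.

**Step 4**
Reactants: 5 benzyl 5-(benzyloxy)-6-[4-(benzyloxy)phenyl]-4-oxo-4H-pyran-2-carboxylate
Product: 6 5-(benzyloxy)-6-[4-(benzyloxy)phenyl]-4-oxo-4H-pyran-2-carboxylic acid
Conditions: LiOH·H2O (1.2 equiv), THF/H2O, 0 °C; then 1 M HCl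
Reagents that add atoms: lithium hydroxide, [Li+].[OH-]
Why: Saponification of an ester activated by the electron-poor pyranone is fast at 0 °C, so it can be run below the conditions under which hydroxide opens 4-pyranones, and the benzyl ethers are inert.

**Step 5**
Reactants: 6 5-(benzyloxy)-6-[4-(benzyloxy)phenyl]-4-oxo-4H-pyran-2-carboxylic acid
Product: 7 5-(benzyloxy)-6-[4-(benzyloxy)phenyl]-4-oxo-4H-pyran-2-carbonyl chloride
Conditions: (COCl)2 (1.5 equiv), DMF (cat.), CH2Cl2, 0 → 20 °C; evaporated and used crude
Reagents that add atoms: oxalyl chloride, O=C(Cl)C(=O)Cl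
Why: Acid chloride formation through the Vilsmeier-type chloroiminium species runs under cold, non-basic conditions that neither cleave the benzyl ethers nor attack the pyranone carbonyl.

**Step 6**
Reactants: 7 5-(benzyloxy)-6-[4-(benzyloxy)phenyl]-4-oxo-4H-pyran-2-carbonyl chloride
Product: 8 2-diazo-1-{5-(benzyloxy)-6-[4-(benzyloxy)phenyl]-4-oxo-4H-pyran-2-yl}ethanone
Conditions: CH2N2 (3 equiv), Et2O/THF, 0 °C, dark
Reagents that add atoms: diazomethane, C=[N+]=[N-]
Why: Acylation of diazomethane by an acid chloride (first stage of the Arndt–Eistert sequence) gives the diazomethyl ketone while excess reagent takes up HCl as chloromethane; acylation at 0 °C should be much faster than dipolar cycloaddition to the pyranone.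

**Step 7**
Reactants: 8 2-diazo-1-{5-(benzyloxy)-6-[4-(benzyloxy)phenyl]-4-oxo-4H-pyran-2-yl}ethanone; 9 ethoxyacetylene
Product: 14 3-(benzyloxy)-2-[4-(benzyloxy)phenyl]-7-ethoxy-5-hydroxy-4H-chromen-4-one, via pyranonylketene 10 (not isolated), via ethoxycyclobutenone 11 (not isolated), via dienylketene 12 (not isolated), via chromenedione tautomer 13 (not isolated)
Conditions: 9 (3 equiv), hν (440 nm LEDs), ClCH2CH2Cl, 20 °C; then 80 °C, sealed tube
Reagents that add atoms: none
Why: Proposed new method: visible light absorbed only by the diazo ketone expels N2 and triggers the Wolff 1,2-shift of the pyranonyl group to give ketene 10, whose carbonyl carbon is attacked by the nucleophilic CH terminus of ethoxyacetylene in a [2+2] cycloaddition to cyclobutenone 11; on heating, 11 opens by four-electron electrocyclic cleavage to dienylketene 12 (the isomer with the pyranonyl group cis to the ketene arm is drained off, the other can revert through 11). Ring A, a six-membered carbocycle, then closes by thermal six-electron (disrotatory) electrocyclization of 12 onto the C2=C3 bond of the pyranone to give dienone 13, and the 4a-hydrogen, lying between two carbonyl groups, moves to oxygen to give phenol 14. The closest known reaction type is the second-generation Danheiser benzannulation, in which aryl, heteroaryl and alkenyl diazomethyl ketones react with alkoxy- and siloxyalkynes by the same cascade; a 4-pyranone C=C bond as the third π component has not been shown, but it gives up less aromatic stabilisation than the benzene and heteroarene rings known to take part. No lasting stereocentre is formed (those of 11 and 13 are lost on the way). The selectivity required is regiochemical: the polarisation of the ynol ether puts the ethoxy-bearing carbon next to the former diazo carbon, so OEt ends at C7 and the ketene carbon becomes C5 with its free hydroxyl, and the ring carbon carrying the ketene arm has the ring oxygen as its other neighbour, so closure can only reach the carbon that becomes C4a. Irradiation near 440 nm, where neither the 3-benzyloxypyranone nor the flavone is expected to absorb appreciably, is chosen so that pyranone photoisomerisation and hydrogen abstraction from the OCH2Ph group do not compete.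

**Step 8**
Reactants: 14 3-(benzyloxy)-2-[4-(benzyloxy)phenyl]-7-ethoxy-5-hydroxy-4H-chromen-4-one
Product: 15 kaempferol (3,5,7-trihydroxy-2-(4-hydroxyphenyl)-4H-chromen-4-one)
Conditions: BBr3 (8 equiv), CH2Cl2, −78 → 25 °C; then H2O
Reagents that add atoms: none
Why: Lewis-acid ether cleavage: boron coordinates each ether oxygen and bromide removes the benzyl groups quickly and the ethyl group more slowly by SN2 attack, a standard way to unmask polyalkoxyflavones without harming the flavonol core.

**Step 9**
Reactants: 15 kaempferol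
Product: 16 kaempferol 3,7,4'-tri-O-sulfate
Conditions: SO3·NMe3 (12 equiv), Et3N, DMA, 65 °C; then Dowex 50W (H+ form), H2O, 0 °C, lyophilisation
Reagents that add atoms: sulfur trioxide–trimethylamine complex, C[N+](C)(C)S(=O)(=O)[O-]
Why: O-Sulfonation of phenols by an amine–SO3 complex takes the hydroxyls at C7, C4' and C3, whereas the 5-OH, held to the C4 carbonyl by a six-membered hydrogen bond, is the least nucleophilic and stays free, as in the exhaustive sulfation of other flavonols.

**Compound list**

1 | comenic acid (5-hydroxy-4-oxo-4H-pyran-2-carboxylic acid) | O=C(O)c1cc(=O)c(O)co1 | starting material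
2 | 6-bromo-5-hydroxy-4-oxo-4H-pyran-2-carboxylic acid | O=C(O)c1cc(=O)c(O)c(Br)o1 | intermediate
3 | benzyl 5-(benzyloxy)-6-bromo-4-oxo-4H-pyran-2-carboxylate | O=C(OCc1ccccc1)c1cc(=O)c(OCc2ccccc2)c(Br)o1 | intermediate
4 | 4-(benzyloxy)phenylboronic acid | OB(O)c1ccc(OCc2ccccc2)cc1 | starting material
5 | benzyl 5-(benzyloxy)-6-[4-(benzyloxy)phenyl]-4-oxo-4H-pyran-2-carboxylate | O=C(OCc1ccccc1)c1cc(=O)c(OCc2ccccc2)c(-c2ccc(OCc3ccccc3)cc2)o1 | intermediate
6 | 5-(benzyloxy)-6-[4-(benzyloxy)phenyl]-4-oxo-4H-pyran-2-carboxylic acid | O=C(O)c1cc(=O)c(OCc2ccccc2)c(-c2ccc(OCc3ccccc3)cc2)o1 | intermediate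
7 | 5-(benzyloxy)-6-[4-(benzyloxy)phenyl]-4-oxo-4H-pyran-2-carbonyl chloride | O=C(Cl)c1cc(=O)c(OCc2ccccc2)c(-c2ccc(OCc3ccccc3)cc2)o1 | intermediate
8 | 2-diazo-1-{5-(benzyloxy)-6-[4-(benzyloxy)phenyl]-4-oxo-4H-pyran-2-yl}ethanone | [N-]=[N+]=CC(=O)c1cc(=O)c(OCc2ccccc2)c(-c2ccc(OCc3ccccc3)cc2)o1 | intermediate
9 | ethoxyacetylene | CCOC#C | starting material
10 | {5-(benzyloxy)-6-[4-(benzyloxy)phenyl]-4-oxo-4H-pyran-2-yl}ketene (not isolated) | O=C=Cc1cc(=O)c(OCc2ccccc2)c(-c2ccc(OCc3ccccc3)cc2)o1 | intermediate
11 | 4-{5-(benzyloxy)-6-[4-(benzyloxy)phenyl]-4-oxo-4H-pyran-2-yl}-3-ethoxycyclobut-2-en-1-one (racemic, not isolated) | O=C1C=C(OCC)C1c1cc(=O)c(OCc2ccccc2)c(-c2ccc(OCc3ccccc3)cc2)o1 | intermediate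
12 | (3E)-4-{5-(benzyloxy)-6-[4-(benzyloxy)phenyl]-4-oxo-4H-pyran-2-yl}-3-ethoxybuta-1,3-dien-1-one (pyranonyl cis to the ketene arm, not isolated) | O=C=C/C(OCC)=C\c1cc(=O)c(OCc2ccccc2)c(-c2ccc(OCc3ccccc3)cc2)o1 | intermediate
13 | 3-(benzyloxy)-2-[4-(benzyloxy)phenyl]-7-ethoxy-4aH-chromene-4,5-dione (racemic keto tautomer, not isolated) | O=C1C=C(OCC)C=C2OC(-c3ccc(OCc4ccccc4)cc3)=C(OCc3ccccc3)C(=O)C12 | intermediate
14 | 3-(benzyloxy)-2-[4-(benzyloxy)phenyl]-7-ethoxy-5-hydroxy-4H-chromen-4-one | O=c1c(OCc2ccccc2)c(-c2ccc(OCc3ccccc3)cc2)oc2cc(OCC)cc(O)c12 | intermediate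
15 | kaempferol | O=c1c(O)c(-c2ccc(O)cc2)oc2cc(O)cc(O)c12 | intermediate
16 | kaempferol 3,7,4'-tri-O-sulfate | O=c1c(OS(=O)(=O)O)c(-c2ccc(OS(=O)(=O)O)cc2)oc2cc(OS(=O)(=O)O)cc(O)c12 | target

**Step count**

Total steps: 9. Longest linear sequence: 9 steps (1 → 16); 4 and 9 enter as bought fragments.

**Steps most likely to fail**

Step 7 (ring A benzannulation, the untested step). What may go wrong: photodecomposition of the pyranone or dimerisation of the ketene outruns the [2+2] step, or the dienylketene does not close onto the pyranone C=C bond and is lost to oligomers. The fallback uses known chemistry and brings ring A in ready-made; it sets out from boronic acid 4 and rejoins at kaempferol 15. Commercial 2'-hydroxy-4',6'-dimethoxyacetophenone is condensed with DMF dimethyl acetal and cyclised with acid to 5,7-dimethoxy-4H-chromen-4-one F1. Oxidative coupling of this chromone with 4 under divalent-palladium catalysis (Pd(OCOCF3)2 with an oxidant such as DDQ; conjugate addition of the aryl group at C2, then dehydrogenation) gives 2-[4-(benzyloxy)phenyl]-5,7-dimethoxy-4H-chromen-4-one F2. Dimethyldioxirane epoxidises the C2=C3 bond to 1a-[4-(benzyloxy)phenyl]-4,6-dimethoxy-1a,7a-dihydro-7H-oxireno[2,3-b]chromen-7-one F3, which TsOH opens to 2-[4-(benzyloxy)phenyl]-3-hydroxy-5,7-dimethoxy-4H-chromen-4-one F4. BBr3 then removes the benzyl and both methyl groups to give 15.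

Step 6 (diazo ketone). What may go wrong: diazomethane adds as a 1,3-dipole across the electron-poor C2=C3 bond of the pyranone (pyrazoline formation) instead of, or after, being acylated. The fallback replaces acylation by diazo transfer; it sets out from acid chloride 7 and returns at diazo ketone 8. Negishi acylation of 7 with MeZnCl and Pd(PPh3)4 gives 2-acetyl-5-(benzyloxy)-6-[4-(benzyloxy)phenyl]-4H-pyran-4-one F5. Its lithium enolate (LiN(SiMe3)2, THF, −78 °C) is acylated with 2,2,2-trifluoroethyl trifluoroacetate to 1-{5-(benzyloxy)-6-[4-(benzyloxy)phenyl]-4-oxo-4H-pyran-2-yl}-4,4,4-trifluorobutane-1,3-dione F6. This is treated without purification with methanesulfonyl azide, Et3N and water in MeCN (detrifluoroacetylative diazo transfer) to give 8.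

Step 9 (sulfation). What may go wrong: incomplete sulfation of the least reactive 3-OH, partial sulfation of the 5-OH under forcing conditions, and hydrolytic loss of sulfate while a highly polar mixture that cannot be chromatographed is being separated. The fallback uses protected sulfate diesters; it sets out from kaempferol 15 and returns at target 16. 2,2,2-Trichloroethyl chlorosulfate with Et3N and DMAP converts the three non-chelated hydroxyls into trichloroethyl sulfate diesters, giving kaempferol 3,7,4'-tris(2,2,2-trichloroethyl sulfate) F7, a neutral compound that can be purified on silica. Zn dust and ammonium formate in MeOH then remove the three trichloroethyl groups by reductive fragmentation, and cation exchange gives 16.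

**Further compounds**

F1 | step 7 | 5,7-dimethoxy-4H-chromen-4-one | O=c1ccoc2cc(OC)cc(OC)c12
F2 | step 7 | 2-[4-(benzyloxy)phenyl]-5,7-dimethoxy-4H-chromen-4-one | O=c1cc(-c2ccc(OCc3ccccc3)cc2)oc2cc(OC)cc(OC)c12
F3 | step 7 | 1a-[4-(benzyloxy)phenyl]-4,6-dimethoxy-1a,7a-dihydro-7H-oxireno[2,3-b]chromen-7-one (racemic) | COc1cc(OC)c2c(c1)OC1(c3ccc(OCc4ccccc4)cc3)OC1C2=O
F4 | step 7 | 2-[4-(benzyloxy)phenyl]-3-hydroxy-5,7-dimethoxy-4H-chromen-4-one | O=c1c(O)c(-c2ccc(OCc3ccccc3)cc2)oc2cc(OC)cc(OC)c12
F5 | step 6 | 2-acetyl-5-(benzyloxy)-6-[4-(benzyloxy)phenyl]-4H-pyran-4-one | CC(=O)c1cc(=O)c(OCc2ccccc2)c(-c2ccc(OCc3ccccc3)cc2)o1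
F6 | step 6 | 1-{5-(benzyloxy)-6-[4-(benzyloxy)phenyl]-4-oxo-4H-pyran-2-yl}-4,4,4-trifluorobutane-1,3-dione | O=C(CC(=O)C(F)(F)F)c1cc(=O)c(OCc2ccccc2)c(-c2ccc(OCc3ccccc3)cc2)o1
F7 | step 9 | kaempferol 3,7,4'-tris(2,2,2-trichloroethyl sulfate) | O=c1c(OS(=O)(=O)OCC(Cl)(Cl)Cl)c(-c2ccc(OS(=O)(=O)OCC(Cl)(Cl)Cl)cc2)oc2cc(OS(=O)(=O)OCC(Cl)(Cl)Cl)cc(O)c12
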